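(The readings were generated by integration for an exercise.)

Leave the flask stirring until 1.0 h and add nothing to it.

| flask | substrate | solid reagent | precatalyst | remark | time |
|---|---|---|---|---|---|
| south-east | 0.067 M | 0.15 M | 10 mM | run made earlier |  |
| south-west | 0.15 M | 0.15 M | 10 mM | run made earlier |  |
| west | 0.10 M | 0.15 M | 5 mM | run made earlier |  |
| flask | 0.10 M | 0.150 M | 10 mM |  | 1.0 h |

| run | time / min | isomer of the product / % | target / % |
|---|---|---|---|
| south-east | 8.00 | 0.7 | 17.5 |
| south-east | 15.0 | 1.2 | 23.4 |
| south-east | 25.0 | 3.0 | 24.9 |
| south-east | 30.0 | 4.5 | 25.1 |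
| south-east | 40.0 | 5.3 | 25.3 |
| south-east | 50.0 | 6.8 | 25.2 |
| south-west | 3.00 | 0 | 7.3 |
| south-west | 10.0 | 1.0 | 20.8 |
| south-west | 15.0 | 2.1 | 23.4 |
| south-west | 25.0 | 2.2 | 25.7 |
| south-west | 40.0 | 4.7 | 24.8 |
| south-west | 50.0 | 6.0 | 24.7 |
| west | 4.00 | 0.6 | 8.8 |
| west | 8.00 | 1.3 | 18.3 |
| west | 15.0 | 2.4 | 23.1 |
| west | 25.0 | 3.2 | 26.0 |
| west | 50.0 | 6.2 | 25.1 |

(scatter of a reading: 0.5 percentage points)

- solid, in amounts per volume of the solution: solid reagent
- at the start none of the solid reagent is in solution

* share of isomer of the product in isomer of the product plus target at 2.0 min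
* share of isomer of the product in isomer of the product plus target at 1.0 h
* which of isomer of the product and target there is more of at 1.0 h

The earlier runs bracket the substrate charge of the flask, and the west run has half its precatalyst, yet at 50.0 min their targets read 25.2%, 24.7% and 25.1%. So I take the flask to follow them, with target flat near 25.0%. Their last isomer readings give 0.0760 /h: this is the isomer creep, the fraction of the substrate charged that appears as isomer per hour.

At the early end I set it beside the first rise of target in the south-west run, 1.46 /h. Creep over creep plus that rate makes the share at 2.0 min about 4.95%, on readings near their scatter of 0.5 percentage points. At the late end the creep gives 7.60% of isomer at 1.0 h against the flat target, so the share is 23.3% and target stays ahead. Do not wait for more target: between 25.0 min and 50.0 min the west run gained more isomer, 3 points, than target, which changed by −0.9 points.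

The forecast stands close to my figures: it gives 5%, 23.5% and target ahead, holding that “isomer looks like a slow parallel route, not a product of target”.

The flask gives 3.21% at 2.0 min and 25.7% at 1.0 h, with target ahead, 24.1% against 8.34% of isomer, by this scheme:

    solid reagent ⇌ coupling partner, rate k1*(cs1 - [coupling partner]) while solid is left; crystals form when [coupling partner] > cs1 (solubility = 0.0820 M, k = 0.0120 /s)
    target + catalyst ⇌ isomer of the product + catalyst, rate k2*[catalyst]*[target] forward; the back reaction follows from the equilibrium constant (k = 0.0200 /M/s)
    substrate + coupling partner ⇌ target (K = 4.40 /M, k = 0.0100 /M/s)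
    substrate + coupling partner ⇌ isomer of the product (K = 640 /M, k = 3.00 × 10⁻⁴ /M/s)
    coupling partner + precatalyst → catalyst + spent reagent (k = 9.30 × 10⁻⁴ /M/s)

In the flask, catalyst stands at 2.01% of its charge after 0.100 h and 23.3% after 1.00 h. The isomer of the flask over the hour makes its creep 0.0834 /h, more than my 0.0760 /h. A neighbour flask with 0.040 M of precatalyst, other charges held, shows a creep of 0.140 /h and ends with a share of 39.0%.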